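(The earlier runs and the new flask are calculated on assumed constants; noise was put on by code.)

- A small charge of free catalyst, 0.250 % of the starting material in amount, has to go round 400 times, so we ask how much catalyst meets the starting material, and for how long.

| flask | starting material | coupling partner | free catalyst | remark | time |
|---|---|---|---|---|---|
| amber | 44 mM | 48.4 mM | 0.11 mM | run made earlier |  |
| teal | 44 mM | 48.4 mM | 0.055 mM | run made earlier |  |
| red | 44 mM | 48.4 mM | 0.083 mM | run made earlier |  |
| oak | 44 mM (fed, over 40.0 min) | 48.4 mM | 0.11 mM | a stirred flask in which starting material is dosed at a steady rate over 40.0 min without added volume, worked up at 50 min | 50 min |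
| maple | 44 mM | 48.4 mM | 0.11 mM | everything together in a closed stirred flask, run for 50 min | 50 min |
| ash | 44 mM | 48.4 mM | 0.11 mM | one stirred flow tank at steady state, fed with the mixture as stated, mean residence time 50 min |  |
| elm | 44 mM | 48.4 mM (fed, over 40.0 min) | 0.11 mM | all but coupling partner at the start; coupling partner goes in evenly over 40.0 min, the run ends at 50 min | 50 min |

- amber (time / min: product / %): 4.00: 7.2; 8.00: 18.4; 15.0: 31.2; 25.0: 49.1; 50.0: 80.3
- teal (time / min: product / %): 4.00: 4.8; 12.0: 14.4; 25.0: 26.1; 40.0: 40.6; 50.0: 47.3
- red (time / min: product / %): 4.00: 6.2; 12.0: 18.3; 25.0: 38.2; 40.0: 58.3; 50.0: 68.0

(readings scatter by 1 percentage point)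

- the stated concentrations are those of everything mixed, before any reaction; amounts are the same in each set-up
- the earlier runs were read with a standard deviation of 1 percentage point
- reactions considered so far: catalyst intermediate B -> catalyst intermediate C; coupling partner + free catalyst -> catalyst intermediate A; catalyst intermediate C -> free catalyst + product; starting material + catalyst intermediate A -> catalyst intermediate B; coupling partner + catalyst intermediate B <-> idle complex
- the feed brings no volume worth counting
- the earlier runs were made in a closed, stirred flask

- order of the set-ups by the amount of product at the outlet or at the end, in percent of the starting material put in, highest first (oak / maple / ash / elm)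
- amount of product at the outlet or at the end, in percent of the starting material put in, oak
- amount of product at the outlet or at the end, in percent of the starting material put in, maple
- amount of product at the outlet or at the end, in percent of the starting material put in, ash
- amount of product at the outlet or at the end, in percent of the starting material put in, elm

- We work with the fraction left. Teal, with half of amber's free catalyst, had 52.7 % of its starting material left at 50.0 min, and amber had 50.9 % left at half that time, so in these runs catalyst and time trade against each other, within a scatter of 1 percentage point on each reading.
- Oak looks nearly the same as maple, which repeats amber: the charges are equal, but oak's starting material goes in evenly, so it arrives on average 20.0 min after the start and stays 30.0 min.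
- That gives oak 30.0 min of amber time, meaning the minutes the starting material spends in the flask times the free catalyst relative to amber's, other charges as in amber.
- Maple has 50 min of amber time, so oak should end with more left than maple's expected 19.7 %, because its amber time is shorter.
- Red at 40.0 min stands close to oak, at 30.2 min of amber time, and had 41.7 % left, so our reckoning for oak is 58.3 % product. It assumes the pace leans on starting material, a guess these runs cannot test, and we make no reckoning of our own for ash or elm.
- The forecast gives oak 68 %, maple 80 %, ash 64 % and elm 72 %, in the order maple > elm > oak > ash. Its oak stands 9.7 points above ours, and of oak against elm it says “This ordering of oak and elm is a judgement call.”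
- The flasks give the order maple > elm > ash > oak, with oak 61.1 %, maple 79.9 %, ash 64.5 % and elm 74.6 %.

    catalyst intermediate B → catalyst intermediate C (k = 3.11 s⁻¹)
    coupling partner + free catalyst → catalyst intermediate A (k = 61.6 M⁻¹ s⁻¹)
    catalyst intermediate C → free catalyst + product (k = 0.421 s⁻¹)
    starting material + catalyst intermediate A → catalyst intermediate B (k = 8.29 M⁻¹ s⁻¹)
    coupling partner + catalyst intermediate B ⇌ idle complex, settled at all times (K = 58.0 M⁻¹)

- At 30.5 min in oak, free catalyst had a half-life of 0.32 s in its step with coupling partner, far shorter than the 21 min of starting material in its step with catalyst intermediate A, and at the end of oak catalyst intermediate A, the resting state, held 64.7 % of the catalyst, with 38.8 % of the starting material left after 30.0 min of amber time. The same oak flask with a quarter of the free catalyst counts 7.64 min of amber time, amber at 8.00 min had 81.6 % left, and that flask ended with 80.7 % left.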